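**Plan**

1. Locants follow the benzofuranone core (O1, C2, C3=C13H2, C3a, C4–C7, C7a; C14 = oxymethyl carbon on C6; C1′ = side-chain stereocentre on C5); Bpin = pinacol boronate, ONf = nonaflate. Cuts: the methacrylate C–O bond, then C14–C6 together with C2–C3 and C2–O1, then C4–C3a and C7–C7a, then C5–C6.
2. Forward: (S)-citronellal gives an acetoxy aldehyde, which is C-acetylated (C5–C6) and silylated to a 1,3-bis(silyloxy)diene; a Diels–Alder reaction with an (E)-β-boryl enone builds the cyclohexene ring; the lactone ring and the C14–C6 bond are then made in one palladium operation; methacrylation and desilylation finish.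
3. Stereochemistry: C1′ comes from (S)-citronellal; C4, C3a and C7a are set together in the endo Diels–Alder reaction of the (E)-diene with the (E)-dienophile under a chiral oxazaborolidinium catalyst; oxidation of C7a–B to C7a–O with retention gives the trans lactone oxygen.
4. Enabling feature: the cycloaddition delivers the tetrasubstituted C5=C6 bond as a regiodefined enol ether (exchanged for a C6 nonaflate) and places the C7a oxygen next to C3a, whose acetyl group becomes an exocyclic enol triflate; the open exocyclic sulfonate and the crowded ring sulfonate react in turn, so CO and then a hydroxymethyl stannane are joined to the core with one catalyst charge.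

Key step: step 13

Assumption: the enantiomer of the oxazaborolidinium catalyst is chosen so that it directs the diene to the enone face that gives the ring configuration of the target.

**Route**

Step 1
Reactants: 1 (S)-citronellal
Product: 2 (6S)-8,8-dimethoxy-2,6-dimethyloct-2-ene
Conditions: HC(OMe)3, MeOH, PPTS (cat.), rt
Reagents that add atoms: trimethyl orthoformate, COC(OC)OC
Why: Acid-catalysed acetalisation with the orthoformate as water scavenger masks the aldehyde for the alkene cleavage and does not touch the stereocentre.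

Step 2
Reactants: 2 (6S)-8,8-dimethoxy-2,6-dimethyloct-2-ene
Product: 3 (4S)-6,6-dimethoxy-4-methylhexan-1-ol
Conditions: O3, CH2Cl2/MeOH, −78 °C; then NaBH4, −78 → 0 °C
Reagents that add atoms: ozone, [O-][O+]=O
Why: Ozonolysis of the only alkene with reductive borohydride work-up should give the primary alcohol directly, the acetal being inert.

Step 3
Reactants: 3 (4S)-6,6-dimethoxy-4-methylhexan-1-ol
Product: 4 (4S)-6,6-dimethoxy-4-methylhexyl acetate
Conditions: Ac2O, pyridine, DMAP (cat.), CH2Cl2, 0 °C → rt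
Reagents that add atoms: acetic anhydride, CC(=O)OC(C)=O
Why: DMAP-catalysed acetylation installs the side-chain acetate, which every later step is chosen to tolerate.

Step 4
Reactants: 4 (4S)-6,6-dimethoxy-4-methylhexyl acetate
Product: 5 (4S)-4-methyl-6-oxohexyl acetate
Conditions: Amberlyst-15, acetone/H2O, rt
Reagents that add atoms: water, O
Why: Acid-catalysed acetal hydrolysis frees the aldehyde without cleaving the primary acetate, and the stereocentre is β to the carbonyl so it cannot epimerise.

Step 5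
Reactants: 5 (4S)-4-methyl-6-oxohexyl acetate
Product: 8 (4S,5Z)-5-(hydroxymethylidene)-4-methyl-6-oxoheptyl acetate (chelated enol of the β-ketoaldehyde), via morpholine enamine 6 (not isolated), via acetyl enaminone 7 (not isolated)
Conditions: morpholine, K2CO3, Et2O, 0 °C → rt; AcCl, Et3N, 0 °C; then 1 M HCl, THF, rt
Reagents that add atoms: acetyl chloride, CC(=O)Cl; water, O
Why: Stork enamine acylation puts the acetyl group on the nucleophilic β-carbon of the aldehyde enamine (future C5), forming C5–C6 regiospecifically, and hydrolysis of the vinylogous amide releases the β-ketoaldehyde as its enol, C1′ never being α to a carbonyl.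

Step 6
Reactants: 8 (4S,5Z)-5-(hydroxymethylidene)-4-methyl-6-oxoheptyl acetate
Product: 10 (4S,5E)-5-{[tert-butyl(dimethyl)silyl]oxymethylidene}-4-methyl-6-[(trimethylsilyl)oxy]hept-6-en-1-yl acetate, via silyloxymethylene ketone 9 (not isolated)
Conditions: TBSOTf (1.05 equiv), Et3N, CH2Cl2, −78 → 0 °C; then TMSOTf, Et3N, 0 °C
Reagents that add atoms: tert-butyldimethylsilyl triflate, CC(C)(C)[Si](C)(C)OS(=O)(=O)C(F)(F)F; trimethylsilyl triflate, C[Si](C)(C)OS(=O)(=O)C(F)(F)F
Why: O-silylation of the formyl-derived enol oxygen followed by soft enolisation of the methyl ketone gives a Danishefsky-type 1,3-bis(silyloxy)diene, and reversible O-silylation of the vinylogous ester should let the C4=C5 bond settle in the (E)-geometry (silyloxy anti to C6) needed for the s-cis diene.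

Step 7
Reactants: 11 but-3-yn-2-ol (racemic)
Product: 12 (3E)-4-(4,4,5,5-tetramethyl-1,3,2-dioxaborolan-2-yl)but-3-en-2-ol (racemic)
Conditions: B2pin2, CuCl (cat.), Xantphos (cat.), NaOt-Bu (cat.), MeOH, THF, rt
Reagents that add atoms: bis(pinacolato)diboron, CC1(C)OB(OC1(C)C)B2OC(C)(C)C(C)(C)O2
Why: Copper-catalysed protoboration of the terminal alkyne (syn borylcupration with boron at the terminal carbon, then protonolysis by methanol) should give the (E)-alkenyl boronate and tolerates the free hydroxyl.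

Step 8
Reactants: 12 (3E)-4-(Bpin)but-3-en-2-ol
Product: 13 (3E)-4-(4,4,5,5-tetramethyl-1,3,2-dioxaborolan-2-yl)but-3-en-2-one
Conditions: Dess–Martin periodinane, CH2Cl2, rt
Reagents that add atoms: none
Why: Dess–Martin oxidation of the allylic alcohol gives the β-boryl enone without affecting the C–B bond or the alkene geometry.

Step 9
Reactants: 10 bis(silyloxy)diene; 13 β-boryl enone
Product: 14 (4S)-4-[(4R,5S,6S)-5-acetyl-6-{[tert-butyl(dimethyl)silyl]oxy}-4-(Bpin)-2-[(trimethylsilyl)oxy]cyclohex-1-en-1-yl]pentyl acetate (target locants: 6-OTMS enol ether, 4-OTBS cis to 3a-acetyl, 7a-Bpin trans to both)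
Conditions: o-tolyl-CBS-oxazaborolidine/Tf2NH (20 mol %, the enantiomer that gives 14), CH2Cl2, −78 → −40 °C; Et3N quench
Reagents that add atoms: none
Why: In this oxazaborolidinium-catalysed Diels–Alder reaction the nucleophilic diene terminus C7 bonds to the enone β-carbon (C7a) and C4 to the α-carbon (C3a), the endo (acetyl) transition state puts C4–OSi cis to C3a–acetyl, the (E)-dienophile geometry puts C7a–B trans to C3a–acetyl, and the catalyst's shielding of one enone face sets the absolute configuration of all three centres independently of the remote C1′ centre.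

Step 10
Reactants: 14 cycloadduct silyl enol ether
Product: 15 (4S)-4-[(4R,5S,6S)-5-acetyl-6-{[tert-butyl(dimethyl)silyl]oxy}-2-{[(nonafluorobutyl)sulfonyl]oxy}-4-(Bpin)cyclohex-1-en-1-yl]pentyl acetate
Conditions: C4F9SO2F, TBAF (10 mol %, anhydrous), THF, −40 → 0 °C
Reagents that add atoms: nonafluorobutane-1-sulfonyl fluoride, FS(=O)(=O)C(F)(F)C(F)(F)C(F)(F)C(F)(F)F
Why: Fluoride-catalysed desilylative sulfonylation of the trimethylsilyl enol ether traps the regiodefined C6 enolate on oxygen, with the electrophile present from the start so that sulfonylation should outrun β-elimination of the C4 silyloxide, and so fixes the C5=C6 position given by the cycloaddition.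

Step 11
Reactants: 15 C6 nonaflate methyl ketone
Product: 16 (4S)-4-[(4R,5S,6S)-6-{[tert-butyl(dimethyl)silyl]oxy}-2-{[(nonafluorobutyl)sulfonyl]oxy}-4-(Bpin)-5-(1-{[(trifluoromethyl)sulfonyl]oxy}ethenyl)cyclohex-1-en-1-yl]pentyl acetate
Conditions: KHMDS, THF, −78 °C; PhNTf2, −78 → −20 °C
Reagents that add atoms: N-phenylbis(trifluoromethanesulfonimide), O=S(=O)(N(c1ccccc1)S(=O)(=O)C(F)(F)F)C(F)(F)F
Why: Kinetic deprotonation of the methyl ketone at its methyl group and O-triflation give the exocyclic enol triflate, the more acidic ketone reacting ahead of the acetate and the hindered C3a methine being left unenolised.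

Step 12
Reactants: 16 bis(enol sulfonate) boronate
Product: 17 (4S)-4-[(4R,5S,6S)-6-{[tert-butyl(dimethyl)silyl]oxy}-4-hydroxy-2-{[(nonafluorobutyl)sulfonyl]oxy}-5-(1-{[(trifluoromethyl)sulfonyl]oxy}ethenyl)cyclohex-1-en-1-yl]pentyl acetate
Conditions: NaBO3·4H2O, THF/H2O, 0 °C → rt
Reagents that add atoms: sodium perborate (NaBO3), [Na+].[O-]OB=O
Why: Perborate oxidation of the secondary alkyl boronate proceeds by 1,2-migration with retention, so the C7a hydroxyl is formed trans to the C3a substituent under conditions mild enough for the acetate and both enol sulfonates.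

Step 13
Reactants: 17 hydroxy bis(enol sulfonate); 18 (tributylstannyl)methanol
Product: 20 [(4S)-4-[(3aS,4S,7aR)-4-{[tert-butyl(dimethyl)silyl]oxy}-6-(hydroxymethyl)-3-methylidene-2-oxo-2,3,3a,4,7,7a-hexahydro-1-benzofuran-5-yl]pentyl] acetate, via lactone nonaflate 19 (not isolated)
Conditions: Pd(PPh3)4 (10 mol %), CO (1 atm), i-Pr2NEt, THF, 25 °C; Ar purge; then 18, LiCl, dioxane, 90 °C
Reagents that add atoms: carbon monoxide, [C-]#[O+]
Why: Pd(0) inserts first into the unhindered exocyclic C3 enol triflate, CO insertion gives the acryloyl-palladium, and the neighbouring C7a hydroxyl captures it (bonds C2–C3 and C2–O1) to give the α-methylene lactone 19; after CO is purged the same catalyst inserts into the ring C6 nonaflate, and chloride exchange, transmetalation from 18 and reductive elimination form C14–C6. The closest known reaction types are the cyclocarbonylation of hydroxy enol triflates to α-methylene lactones and the Stille–Kosugi hydroxymethylation of enol triflates with (tributylstannyl)methanol, run here in sequence in one flask so that three components (core, CO, C1 stannane) are joined. The lactone ring (O1, C2, C3, C3a, C7a) closes by 5-exo-trig attack of O7a on the acylpalladium carbon and is trans-fused because the C3a and C7a substituents are already trans. No new stereocentre is formed; C3a, C4 and C7a are carried through and the C5=C6 geometry is fixed by the ring. The step needs site selectivity between two enol sulfonates, which the substrate secures sterically (terminal exocyclic triflate against a tetrasubstituted ring nonaflate flanked by the branched C1′ group on C5 and the silyloxy-bearing C4), and it needs CO to be absent in the second stage so that C6 is hydroxymethylated and not acylated. Joining C14 last leaves C14–OH as the only free hydroxyl for the methacrylate.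

Step 14
Reactants: 20 hydroxymethyl lactone
Product: 21 [(3aS,4S,7aR)-5-[(2S)-5-acetoxypentan-2-yl]-4-{[tert-butyl(dimethyl)silyl]oxy}-3-methylidene-2-oxo-2,3,3a,4,7,7a-hexahydro-1-benzofuran-6-yl]methyl 2-methylprop-2-enoate
Conditions: methacrylic anhydride, Et3N, DMAP (cat.), CH2Cl2, 0 °C
Reagents that add atoms: methacrylic anhydride, C=C(C)C(=O)OC(=O)C(C)=C
Why: DMAP-catalysed acylation of the only free hydroxyl (primary, allylic) installs the methacrylate while C4–O is still silylated.

Step 15
Reactants: 21 methacrylate silyl ether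
Product: 22 [(4S)-4-[(3aR,4S,7aR)-4-hydroxy-3-methylidene-6-[(2-methylprop-2-enoyloxy)methyl]-2-oxo-3a,4,7,7a-tetrahydro-1-benzofuran-5-yl]pentyl] acetate (target)
Conditions: HF·pyridine, pyridine/THF, 0 °C → rt
Reagents that add atoms: none
Why: Fluoride-driven desilylation under non-basic conditions frees the C4 hydroxyl without ester cleavage, conjugate addition to the α-methylene lactone or lactone migration to O4.

**Compound list**

1 | (S)-citronellal, (3S)-3,7-dimethyloct-6-enal | O=CC[C@@H](C)CCC=C(C)C | starting material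
2 | (6S)-8,8-dimethoxy-2,6-dimethyloct-2-ene | COC(OC)C[C@@H](C)CCC=C(C)C | intermediate
3 | (4S)-6,6-dimethoxy-4-methylhexan-1-ol | COC(OC)C[C@@H](C)CCCO | intermediate
4 | (4S)-6,6-dimethoxy-4-methylhexyl acetate | COC(OC)C[C@@H](C)CCCOC(C)=O | intermediate
5 | (4S)-4-methyl-6-oxohexyl acetate | O=CC[C@@H](C)CCCOC(C)=O | intermediate
6 | (4S,5E)-4-methyl-6-(morpholin-4-yl)hex-5-en-1-yl acetate | O1CCN(CC1)/C=C/[C@@H](C)CCCOC(C)=O | intermediate (not isolated)
7 | (4S,5E)-4-methyl-5-(morpholin-4-ylmethylidene)-6-oxoheptyl acetate | CC(=O)/C(=C/N1CCOCC1)[C@@H](C)CCCOC(C)=O | intermediate (not isolated)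
8 | (4S,5Z)-5-(hydroxymethylidene)-4-methyl-6-oxoheptyl acetate | CC(=O)/C(=C\O)[C@@H](C)CCCOC(C)=O | intermediate
9 | (4S,5E)-5-{[tert-butyl(dimethyl)silyl]oxymethylidene}-4-methyl-6-oxoheptyl acetate | CC(=O)/C(=C/O[Si](C)(C)C(C)(C)C)[C@@H](C)CCCOC(C)=O | intermediate (not isolated)
10 | (4S,5E)-5-{[tert-butyl(dimethyl)silyl]oxymethylidene}-4-methyl-6-[(trimethylsilyl)oxy]hept-6-en-1-yl acetate | C=C(O[Si](C)(C)C)/C(=C/O[Si](C)(C)C(C)(C)C)[C@@H](C)CCCOC(C)=O | intermediate
11 | but-3-yn-2-ol (racemic) | CC(O)C#C | starting material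
12 | (3E)-4-(4,4,5,5-tetramethyl-1,3,2-dioxaborolan-2-yl)but-3-en-2-ol (racemic) | CC(O)/C=C/B1OC(C)(C)C(C)(C)O1 | intermediate
13 | (3E)-4-(4,4,5,5-tetramethyl-1,3,2-dioxaborolan-2-yl)but-3-en-2-one | CC(=O)/C=C/B1OC(C)(C)C(C)(C)O1 | intermediate
14 | (4S)-4-[(4R,5S,6S)-5-acetyl-6-{[tert-butyl(dimethyl)silyl]oxy}-4-(Bpin)-2-[(trimethylsilyl)oxy]cyclohex-1-en-1-yl]pentyl acetate | C[Si](C)(C)OC1=C([C@@H](C)CCCOC(C)=O)[C@@H](O[Si](C)(C)C(C)(C)C)[C@@H](C(C)=O)[C@H](B2OC(C)(C)C(C)(C)O2)C1 | intermediate
15 | (4S)-4-[(4R,5S,6S)-5-acetyl-6-{[tert-butyl(dimethyl)silyl]oxy}-2-{[(nonafluorobutyl)sulfonyl]oxy}-4-(Bpin)cyclohex-1-en-1-yl]pentyl acetate | FC(F)(F)C(F)(F)C(F)(F)C(F)(F)S(=O)(=O)OC1=C([C@@H](C)CCCOC(C)=O)[C@@H](O[Si](C)(C)C(C)(C)C)[C@@H](C(C)=O)[C@H](B2OC(C)(C)C(C)(C)O2)C1 | intermediate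
16 | (4S)-4-[(4R,5S,6S)-6-{[tert-butyl(dimethyl)silyl]oxy}-2-{[(nonafluorobutyl)sulfonyl]oxy}-4-(Bpin)-5-(1-{[(trifluoromethyl)sulfonyl]oxy}ethenyl)cyclohex-1-en-1-yl]pentyl acetate | FC(F)(F)C(F)(F)C(F)(F)C(F)(F)S(=O)(=O)OC1=C([C@@H](C)CCCOC(C)=O)[C@@H](O[Si](C)(C)C(C)(C)C)[C@@H](C(=C)OS(=O)(=O)C(F)(F)F)[C@H](B2OC(C)(C)C(C)(C)O2)C1 | intermediate
17 | (4S)-4-[(4R,5S,6S)-6-{[tert-butyl(dimethyl)silyl]oxy}-4-hydroxy-2-{[(nonafluorobutyl)sulfonyl]oxy}-5-(1-{[(trifluoromethyl)sulfonyl]oxy}ethenyl)cyclohex-1-en-1-yl]pentyl acetate | FC(F)(F)C(F)(F)C(F)(F)C(F)(F)S(=O)(=O)OC1=C([C@@H](C)CCCOC(C)=O)[C@@H](O[Si](C)(C)C(C)(C)C)[C@@H](C(=C)OS(=O)(=O)C(F)(F)F)[C@H](O)C1 | intermediate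
18 | (tributylstannyl)methanol | CCCC[Sn](CCCC)(CCCC)CO | starting material
19 | [(4S)-4-[(3aS,4S,7aR)-4-{[tert-butyl(dimethyl)silyl]oxy}-3-methylidene-6-{[(nonafluorobutyl)sulfonyl]oxy}-2-oxo-2,3,3a,4,7,7a-hexahydro-1-benzofuran-5-yl]pentyl] acetate | FC(F)(F)C(F)(F)C(F)(F)C(F)(F)S(=O)(=O)OC1=C([C@@H](C)CCCOC(C)=O)[C@@H](O[Si](C)(C)C(C)(C)C)[C@H]2C(=C)C(=O)O[C@@H]2C1 | intermediate (not isolated)
20 | [(4S)-4-[(3aS,4S,7aR)-4-{[tert-butyl(dimethyl)silyl]oxy}-6-(hydroxymethyl)-3-methylidene-2-oxo-2,3,3a,4,7,7a-hexahydro-1-benzofuran-5-yl]pentyl] acetate | OCC1=C([C@@H](C)CCCOC(C)=O)[C@@H](O[Si](C)(C)C(C)(C)C)[C@H]2C(=C)C(=O)O[C@@H]2C1 | intermediate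
21 | [(3aS,4S,7aR)-5-[(2S)-5-acetoxypentan-2-yl]-4-{[tert-butyl(dimethyl)silyl]oxy}-3-methylidene-2-oxo-2,3,3a,4,7,7a-hexahydro-1-benzofuran-6-yl]methyl 2-methylprop-2-enoate | C=C(C)C(=O)OCC1=C([C@@H](C)CCCOC(C)=O)[C@@H](O[Si](C)(C)C(C)(C)C)[C@H]2C(=C)C(=O)O[C@@H]2C1 | intermediate
22 | [(4S)-4-[(3aR,4S,7aR)-4-hydroxy-3-methylidene-6-[(2-methylprop-2-enoyloxy)methyl]-2-oxo-3a,4,7,7a-tetrahydro-1-benzofuran-5-yl]pentyl] acetate | C=C(C)C(=O)OCC1=C([C@@H](C)CCCOC(C)=O)[C@@H](O)[C@H]2C(=C)C(=O)O[C@@H]2C1 | target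

**Count and risks**

Total steps: 15. Longest linear sequence: 13 (steps 1–6 and 9–15; steps 7–8 make the dienophile).

Step 13. The hydroxymethyl group may transfer too slowly from tin to the crowded alkenylpalladium at C6, so that isomerisation or oligomerisation of the α-methylene lactone and protodestannylation take over. The fallback stops the operation after the carbonylation stage and isolates 19. Palladium-catalysed reductive carbonylation (Pd(OAc)2, dppp, CO, Et3SiH, Et3N, DMF, 70 °C) then converts the nonaflate into the 6-formyl lactone F1, in which C14 comes from CO. Luche reduction of F1 (NaBH4, CeCl3·7H2O, MeOH, −78 °C) returns to the route at 20.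

Step 9. The catalyst may give poor facial discrimination, or the strong Lewis acid may desilylate the bis(silyloxy)diene before cycloaddition. The fallback sets out from 10 and moves stereocontrol to a covalently bound auxiliary. Propiolic acid is coupled to (R)-4-benzyloxazolidin-2-one (PivCl, Et3N, LiCl) to give the N-propioloyl imide F2. Copper-catalysed protoboration as in step 7 gives the (E)-β-boryl acryloyl imide F3. Me2AlCl-promoted cycloaddition of the chelated imide with 10 (CH2Cl2, −78 °C) gives the imide cycloadduct F4, the benzyl group shielding one face (the auxiliary enantiomer is chosen by the chelate model). LiSEt (THF, −20 °C) releases the auxiliary and gives the ethyl thioester F5. Me2CuLi (THF, −78 °C) converts F5 into the methyl ketone 14, where the route resumes.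

Step 15. Cleavage of the hindered allylic silyl ether may be slow, and under forcing conditions ionisation at C4, loss of the methacrylate or migration of the lactone to O4 may compete. The fallback sets out from 20 and removes the silyl group before the methacrylate is present (aq HF, MeCN, 0 °C), giving the 4,14-diol F6. The primary allylic hydroxyl of F6 is then acylated selectively (methacryloyl chloride, 2,4,6-collidine, CH2Cl2, −78 °C), which gives 22 directly.

**Further compounds**

F1 | step 13 | [(4S)-4-[(3aS,4S,7aR)-4-{[tert-butyl(dimethyl)silyl]oxy}-6-formyl-3-methylidene-2-oxo-2,3,3a,4,7,7a-hexahydro-1-benzofuran-5-yl]pentyl] acetate | O=CC1=C([C@@H](C)CCCOC(C)=O)[C@@H](O[Si](C)(C)C(C)(C)C)[C@H]2C(=C)C(=O)O[C@@H]2C1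
F2 | step 9 | (4R)-4-benzyl-3-propioloyloxazolidin-2-one | C#CC(=O)N1[C@H](Cc2ccccc2)COC1=O
F3 | step 9 | (4R)-4-benzyl-3-[(2E)-3-(4,4,5,5-tetramethyl-1,3,2-dioxaborolan-2-yl)prop-2-enoyl]oxazolidin-2-one | O=C(/C=C/B1OC(C)(C)C(C)(C)O1)N2[C@H](Cc3ccccc3)COC2=O
F4 | step 9 | imide cycloadduct, analogue of 14 with the (4R)-4-benzyl-2-oxooxazolidine-3-carbonyl group in place of acetyl | C[Si](C)(C)OC1=C([C@@H](C)CCCOC(C)=O)[C@@H](O[Si](C)(C)C(C)(C)C)[C@@H](C(=O)N2[C@H](Cc3ccccc3)COC2=O)[C@H](B4OC(C)(C)C(C)(C)O4)C1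
F5 | step 9 | S-ethyl thioester, analogue of 14 with C(=O)SEt in place of acetyl | C[Si](C)(C)OC1=C([C@@H](C)CCCOC(C)=O)[C@@H](O[Si](C)(C)C(C)(C)C)[C@@H](C(=O)SCC)[C@H](B2OC(C)(C)C(C)(C)O2)C1
F6 | step 15 | [(4S)-4-[(3aR,4S,7aR)-4-hydroxy-6-(hydroxymethyl)-3-methylidene-2-oxo-3a,4,7,7a-tetrahydro-1-benzofuran-5-yl]pentyl] acetate | OCC1=C([C@@H](C)CCCOC(C)=O)[C@@H](O)[C@H]2C(=C)C(=O)O[C@@H]2C1
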